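**Plan**

- Retrosynthesis: ring C of the isoflavone (O1, C2, C3, C4, C4a, C8a) is first exchanged for its redox isomer, a 4-hydroxy-3-arylcoumarin with C2 as lactone carbonyl and C4 as enol. That ring is cut at O1–C2 and at C4–C4a into 3-methoxyphenol (ring A with O1) and an arylmalonate (C2, C3, C4, with ring B on C3), activated as its bis(2,4,6-trichlorophenyl) ester.
- The malonate is cut at C3–CO2H (carboxylation of the arylacetic acid), the acid at its CH2–C bond (one-carbon homologation of the chromene aldehyde), and the dimethylpyran ring of ring B at O–CMe2 and C4a–C4 (2,4-dihydroxybenzaldehyde plus prenal).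
- Forward: the pyran ring of ring B arises first (step 1), the side chain grows carbon by carbon (steps 3 and 5), ring C closes as the coumarin (step 7), and the carbonyl is moved from C2 to C4 (steps 8 and 9).
- Stereochemistry: the target has no stereocentre. Only regiochemistry has to be controlled: chromenylation at the carbon between the two hydroxyls, acylation of ring A para to its methoxyl, and methylation on the C4 oxygen.

Key step: step 7

**Route**

Step 1
Reactants: 1 2,4-dihydroxybenzaldehyde; 2 3-methylbut-2-enal (prenal)
Product: 4 5-hydroxy-2,2-dimethyl-2H-chromene-6-carbaldehyde, via ortho-quinone methide 3 (not isolated)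
Conditions: pyridine, 140 °C (sealed tube)
Reagents that add atoms: none
Why: Knoevenagel-type condensation at the ring carbon between the two hydroxyls (the 2-hydroxyl is held by a hydrogen bond to the aldehyde, so the 4-hydroxyl and its ortho carbon react) gives ortho-quinone methide 3, whose oxa-6π electrocyclisation closes the dimethylpyran ring, a standard chromenylation of resorcinol aldehydes.

Step 2
Reactants: 4 5-hydroxy-2,2-dimethyl-2H-chromene-6-carbaldehyde
Product: 5 5-methoxy-2,2-dimethyl-2H-chromene-6-carbaldehyde
Conditions: MeI, K2CO3, DMF, 40 °C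
Reagents that add atoms: iodomethane, CI
Why: Williamson ether synthesis, in which carbonate in DMF deprotonates the chelated phenol and the phenoxide is methylated on oxygen while the aldehyde and the chromene alkene stay inert.

Step 3
Reactants: 5 5-methoxy-2,2-dimethyl-2H-chromene-6-carbaldehyde
Product: 7 2-(5-methoxy-2,2-dimethyl-2H-chromen-6-yl)acetonitrile, via tosyloxazoline 6 (not isolated)
Conditions: TosMIC, KOt-Bu, DME, −40 °C; then MeOH, reflux
Reagents that add atoms: tosylmethyl isocyanide (TosMIC), Cc1ccc(cc1)S(=O)(=O)C[N+]#[C-]
Why: Van Leusen reductive cyanation, in which the TosMIC anion adds to the aldehyde and closes to tosyloxazoline 6, excess base opens the ring, and methanol removes the N-formyl group as methyl formate with loss of sulfinate, so the aldehyde carbon becomes a CH2 group carrying the nitrile under wholly basic conditions that the chromene tolerates.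

Step 4
Reactants: 7 2-(5-methoxy-2,2-dimethyl-2H-chromen-6-yl)acetonitrile
Product: 8 2-(5-methoxy-2,2-dimethyl-2H-chromen-6-yl)acetic acid
Conditions: KOH, EtOH–H2O, reflux; then 1 M HCl, 0 °C
Reagents that add atoms: potassium hydroxide, [K+].[OH-]; water, O
Why: Alkaline hydrolysis of a nitrile through the primary amide to the carboxylate, to which the aryl ethers and the chromene are inert, followed by cold acidification to free the acid.

Step 5
Reactants: 8 2-(5-methoxy-2,2-dimethyl-2H-chromen-6-yl)acetic acid
Product: 10 2-(5-methoxy-2,2-dimethyl-2H-chromen-6-yl)malonic acid, via dilithium enediolate 9 (not isolated)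
Conditions: LiN(i-Pr)2 (2.2 equiv), THF, −78 to 0 °C; CO2, −78 °C; then cold 1 M HCl
Reagents that add atoms: carbon dioxide, O=C=O
Why: Ivanov-type carboxylation, in which two equivalents of amide base give enediolate 9, carbon dioxide carboxylates it on carbon to the malonate dianion, and acidification in the cold frees the diacid without decarboxylation.

Step 6
Reactants: 10 2-(5-methoxy-2,2-dimethyl-2H-chromen-6-yl)malonic acid; 11 2,4,6-trichlorophenol (2 equiv)
Product: 12 bis(2,4,6-trichlorophenyl) 2-(5-methoxy-2,2-dimethyl-2H-chromen-6-yl)malonate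
Conditions: DCC (2.1 equiv), CH2Cl2, 0 °C to rt
Reagents that add atoms: none
Why: Carbodiimide esterification (active ester formation of the Steglich type), in which each carboxyl is activated as the O-acylisourea and captured by the acidic phenol at or below room temperature, so the diacid is neither heated nor exposed to mineral acid that could decarboxylate it or attack the chromene.

Step 7
Reactants: 12 bis(2,4,6-trichlorophenyl) 2-(5-methoxy-2,2-dimethyl-2H-chromen-6-yl)malonate; 13 3-methoxyphenol
Product: 16 4-hydroxy-7-methoxy-3-(5-methoxy-2,2-dimethyl-2H-chromen-6-yl)-2H-chromen-2-one, via mixed aryl malonate 14 (not isolated), via aryloxycarbonyl ketene 15 (not isolated)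
Conditions: Ph2O, 200–210 °C, argon
Reagents that add atoms: none
Why: Heating exchanges one trichlorophenyl group for the phenol to give mixed malonate 14 (new O1–C2 bond), and thermal loss of the second trichlorophenol from 14 gives aryloxycarbonyl ketene 15. The ketene carbon then acylates the ring A carbon ortho to the ester oxygen through a six-membered transition state (new C4–C4a bond), and tautomerisation to the 4-hydroxycoumarin makes the sequence irreversible. The closest known reaction type is the thermal cyclocondensation of phenols with bis(2,4,6-trichlorophenyl) malonates to 4-hydroxycoumarins. Ring C closes by intramolecular C-acylation of the arene, a 6-exo-dig attack on the ketene carbonyl, and no stereocentre is formed. The step needs acylation para and not ortho to the ring A methoxyl; the carbon between the two oxygens is the more hindered of the two sites ortho to the ester oxygen, so the 7-methoxy series should result. Ring B should survive because the medium is neutral and the temperature lies in the range that 2,2-dimethylchromenes meet in their own thermal syntheses, and the aryl group on C3 blocks a second annulation.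

Step 8
Reactants: 16 4-hydroxy-7-methoxy-3-(5-methoxy-2,2-dimethyl-2H-chromen-6-yl)-2H-chromen-2-one
Product: 17 4,7-dimethoxy-3-(5-methoxy-2,2-dimethyl-2H-chromen-6-yl)-2H-chromen-2-one
Conditions: Me2SO4, K2CO3, acetone, reflux
Reagents that add atoms: dimethyl sulfate, COS(=O)(=O)OC
Why: O-alkylation of the 4-hydroxycoumarin, a vinylogous carboxylic acid, by the hard electrophile dimethyl sulfate under carbonate in acetone should give the 4-methyl ether, C3 being fully substituted and shielded by the ortho-methoxyaryl group.

Step 9
Reactants: 17 4,7-dimethoxy-3-(5-methoxy-2,2-dimethyl-2H-chromen-6-yl)-2H-chromen-2-one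
Product: 20 7-methoxy-3-(5-methoxy-2,2-dimethyl-2H-chromen-6-yl)-4H-chromen-4-one (target), via lactol 18 (not isolated), via 2-hydroxyisoflavanone 19 (not isolated)
Conditions: i-Bu2AlH (1.2 equiv), CH2Cl2, −78 °C; then 1 M HCl, THF, 0 °C to rt
Reagents that add atoms: water, O
Why: Proposed new method: hydride adds once to the lactone carbonyl of the vinylogous carbonate and the aluminium hemiacetal holds at −78 °C, giving lactol 18 on protonation; aqueous acid then protonates the enol ether at C3, water adds to C4 and methanol leaves to give 2-hydroxyisoflavanone 19, and acid-catalysed loss of water across C2–C3 gives the pyranone, so the carbonyl ends at C4 and C2 at the aldehyde level; the closest known reaction types are the i-Bu2AlH half-reduction of coumarins to 2H-chromen-2-ols, the reduction–hydrolysis 1,3-carbonyl transposition of β-alkoxy enones (Stork–Danheiser) and the acid dehydration of 2-hydroxyisoflavanones.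

**Compound list**

1 | 2,4-dihydroxybenzaldehyde | O=Cc1ccc(O)cc1O | starting material
2 | 3-methylbut-2-enal (prenal) | CC(C)=CC=O | starting material
3 | (Z)-2-hydroxy-3-(3-methylbut-2-en-1-ylidene)-4-oxocyclohexa-1,5-diene-1-carbaldehyde (ortho-quinone methide, not isolated) | O=CC1=C(O)/C(=C/C=C(C)C)C(=O)C=C1 | intermediate
4 | 5-hydroxy-2,2-dimethyl-2H-chromene-6-carbaldehyde | O=Cc1ccc2OC(C)(C)C=Cc2c1O | intermediate
5 | 5-methoxy-2,2-dimethyl-2H-chromene-6-carbaldehyde | COc1c(C=O)ccc2OC(C)(C)C=Cc12 | intermediate
6 | 5-(5-methoxy-2,2-dimethyl-2H-chromen-6-yl)-4-tosyl-4,5-dihydro-1,3-oxazole (racemic, both stereocentres lost in the same step, not isolated) | Cc1ccc(cc1)S(=O)(=O)C2N=COC2c3ccc4OC(C)(C)C=Cc4c3OC | intermediate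
7 | 2-(5-methoxy-2,2-dimethyl-2H-chromen-6-yl)acetonitrile | COc1c(CC#N)ccc2OC(C)(C)C=Cc12 | intermediate
8 | 2-(5-methoxy-2,2-dimethyl-2H-chromen-6-yl)acetic acid | COc1c(CC(=O)O)ccc2OC(C)(C)C=Cc12 | intermediate
9 | dilithium 2-(5-methoxy-2,2-dimethyl-2H-chromen-6-yl)ethene-1,1-diolate (not isolated) | [Li+].[Li+].COc1c(C=C([O-])[O-])ccc2OC(C)(C)C=Cc12 | intermediate
10 | 2-(5-methoxy-2,2-dimethyl-2H-chromen-6-yl)malonic acid | COc1c(C(C(=O)O)C(=O)O)ccc2OC(C)(C)C=Cc12 | intermediate
11 | 2,4,6-trichlorophenol | Oc1c(Cl)cc(Cl)cc1Cl | starting material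
12 | bis(2,4,6-trichlorophenyl) 2-(5-methoxy-2,2-dimethyl-2H-chromen-6-yl)malonate | COc1c(C(C(=O)Oc3c(Cl)cc(Cl)cc3Cl)C(=O)Oc4c(Cl)cc(Cl)cc4Cl)ccc2OC(C)(C)C=Cc12 | intermediate
13 | 3-methoxyphenol | COc1cccc(O)c1 | starting material
14 | 3-methoxyphenyl 2,4,6-trichlorophenyl 2-(5-methoxy-2,2-dimethyl-2H-chromen-6-yl)malonate (racemic, not isolated) | COc1cccc(OC(=O)C(C(=O)Oc2c(Cl)cc(Cl)cc2Cl)c3ccc4OC(C)(C)C=Cc4c3OC)c1 | intermediate
15 | 3-methoxyphenyl 2-(5-methoxy-2,2-dimethyl-2H-chromen-6-yl)-3-oxoprop-2-enoate (aryloxycarbonyl ketene, not isolated) | COc1cccc(OC(=O)C(=C=O)c2ccc3OC(C)(C)C=Cc3c2OC)c1 | intermediate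
16 | 4-hydroxy-7-methoxy-3-(5-methoxy-2,2-dimethyl-2H-chromen-6-yl)-2H-chromen-2-one | COc1ccc2c(O)c(-c3ccc4OC(C)(C)C=Cc4c3OC)c(=O)oc2c1 | intermediate
17 | 4,7-dimethoxy-3-(5-methoxy-2,2-dimethyl-2H-chromen-6-yl)-2H-chromen-2-one | COc1ccc2c(OC)c(-c3ccc4OC(C)(C)C=Cc4c3OC)c(=O)oc2c1 | intermediate
18 | 4,7-dimethoxy-3-(5-methoxy-2,2-dimethyl-2H-chromen-6-yl)-2H-chromen-2-ol (racemic lactol, not isolated) | COc1ccc2C(OC)=C(c3ccc4OC(C)(C)C=Cc4c3OC)C(O)Oc2c1 | intermediate
19 | 2-hydroxy-7-methoxy-3-(5-methoxy-2,2-dimethyl-2H-chromen-6-yl)chroman-4-one (racemic diastereomers, stereocentres lost on dehydration, not isolated) | COc1ccc2C(=O)C(c3ccc4OC(C)(C)C=Cc4c3OC)C(O)Oc2c1 | intermediate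
20 | 7-methoxy-3-(5-methoxy-2,2-dimethyl-2H-chromen-6-yl)-4H-chromen-4-one | COc1ccc2c(=O)c(-c3ccc4OC(C)(C)C=Cc4c3OC)coc2c1 | target

**Summary**

Total step count: 9. Longest linear sequence: 9 steps, from 1 to 20; 11 and 13 enter as purchased materials at steps 6 and 7.

**Steps most likely to fail**

1. Step 9 (proposed new method). The aluminium hemiacetal may open to the phenoxide aldehyde at low temperature and be reduced a second time, or the enol ether may hydrolyse sluggishly so that the acid needed begins to hydrate the chromene alkene. The fallback uses known chemistry and leaves the route at 16, before the methylation. Aqueous NaOH in ethanol at reflux opens the lactone, and the β-keto acid loses carbon dioxide on acidification to give the deoxybenzoin 1-(2-hydroxy-4-methoxyphenyl)-2-(5-methoxy-2,2-dimethyl-2H-chromen-6-yl)ethan-1-one F1. Heating F1 with N,N-dimethylformamide dimethyl acetal in toluene forms the enaminone 3-(dimethylamino)-1-(2-hydroxy-4-methoxyphenyl)-2-(5-methoxy-2,2-dimethyl-2H-chromen-6-yl)prop-2-en-1-one F2, which cyclises with loss of dimethylamine and rejoins the route at 20. Both operations are standard (alkaline degradation of 3-aryl-4-hydroxycoumarins, deoxybenzoin route to isoflavones) and keep ring B under basic or neutral conditions. The cost is that C2 is removed and put back.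

2. Step 7 (key step). At 200 °C the dimethylpyran ring may open electrocyclically and drift away by hydrogen shift, the malonate may lose carbon dioxide before C-acylation, or acylation may go in part to the carbon between the two oxygens of ring A. The fallback sets out from 8. Carbodiimide coupling (DCC, catalytic 4-(dimethylamino)pyridine, CH2Cl2) with purchased methyl 2-hydroxy-4-methoxybenzoate gives the ester methyl 4-methoxy-2-{[2-(5-methoxy-2,2-dimethyl-2H-chromen-6-yl)acetyl]oxy}benzoate F3. NaH in THF then brings about the intramolecular Claisen condensation (Dieckmann type) of the arylacetate enolate onto the methyl ester, with loss of methanol, and the route is rejoined at 16. This variant fixes the ring A regiochemistry in the purchased salicylate and never exceeds the boiling point of THF, but it closes ring C at C3–C4 and no longer at C4–C4a.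

3. Step 6. The hindered, weakly nucleophilic phenol may acylate so slowly that the O-acylisourea rearranges to the N-acylurea or the half ester loses carbon dioxide. The fallback sets out from 10. Oxalyl chloride with catalytic DMF in CH2Cl2 at 0 °C converts the diacid into 2-(5-methoxy-2,2-dimethyl-2H-chromen-6-yl)malonyl dichloride F4. Addition of F4 to 11 and triethylamine at −20 °C acylates the phenoxide through the acid chloride (or the chlorocarbonyl ketene derived from it), and the route is rejoined at 12.

Further compounds
F1 | step 9 | 1-(2-hydroxy-4-methoxyphenyl)-2-(5-methoxy-2,2-dimethyl-2H-chromen-6-yl)ethan-1-one | COc1ccc(C(=O)Cc2ccc3OC(C)(C)C=Cc3c2OC)c(O)c1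
F2 | step 9 | 3-(dimethylamino)-1-(2-hydroxy-4-methoxyphenyl)-2-(5-methoxy-2,2-dimethyl-2H-chromen-6-yl)prop-2-en-1-one (alkene geometry mobile) | COc1ccc(C(=O)C(=CN(C)C)c2ccc3OC(C)(C)C=Cc3c2OC)c(O)c1
F3 | step 7 | methyl 4-methoxy-2-{[2-(5-methoxy-2,2-dimethyl-2H-chromen-6-yl)acetyl]oxy}benzoate | COC(=O)c1ccc(OC)cc1OC(=O)Cc2ccc3OC(C)(C)C=Cc3c2OC
F4 | step 6 | 2-(5-methoxy-2,2-dimethyl-2H-chromen-6-yl)malonyl dichloride | COc1c(C(C(=O)Cl)C(=O)Cl)ccc2OC(C)(C)C=Cc12
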